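**Retrosynthetic overview**

- Target ⇐ α-face epoxidation of C11=C20 ⇐ tetraacetate ⇐ SN2 chloride for C6–OH ⇐ 6,8-diol lactone ⇐ O6-tethered oxa-Michael addition to a C8=C17 butenolide.
- Ten-membered ring ⇐ intramolecular B-alkyl Suzuki–Miyaura coupling forming C4–C5 (C3=C4 vinyl group + 2-bromoallyl unit).
- Open-chain precursor ⇐ Mukaiyama aldol (C9–C10) of a ring A silyl enol ether with a 4-formylbutenolide; the butenolide ⇐ dihydroxyacetone (Wittig/lactonisation) + 2-bromoacrolein (asymmetric vinylogous aldol, C6/C7).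
- Ring A ⇐ anti cuprate methylation (quaternary C1) and chelation-controlled vinylation (C2) of a γ-keto enoate ⇐ key step: enzymatic dearomatising cis-dihydroxylation of ethyl benzoate (C13 and C14, >99% ee).
- Ring order: ring A (from the arene) → butenolide (separate fragment) → ten-membered carbocycle → saturated hydroxy-lactone → spiro-epoxide.

Assumptions: intermediates carry briarane numbering (C1–C20); 2-bromoacrolein is bought (or made fresh from acrolein); (S)-BINOL/Ti(OiPr)4 is taken to give the (5R)-threo adduct in step 10, otherwise the (R)-ligand is used.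

**Ring A fragment**

Step 1
Reactants: 1 ethyl benzoate
Product: 2 ethyl (5S,6R)-5,6-dihydroxycyclohexa-1,3-diene-1-carboxylate
Conditions: E. coli JM109(pDTG601A) whole cells (toluene dioxygenase), O2, glucose, phosphate buffer pH 7, 35 °C
Reagents that add atoms: dioxygen O=O
Why: Enzymatic dearomatising cis-dihydroxylation (arene cis-dihydrodiol formation): the dioxygenase adds both oxygens to the 2,3-bond from one face, giving the (5S,6R)-diol that fixes C14 (R) and C13 (S) and is the source of all ring A chirality.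

Step 2
Reactants: 2 ethyl (5S,6R)-5,6-dihydroxycyclohexa-1,3-diene-1-carboxylate
Product: 3 ethyl (3aR,7aS)-2,2-dimethyl-3a,7a-dihydro-1,3-benzodioxole-4-carboxylate
Conditions: 2,2-dimethoxypropane, TsOH·H2O (cat.), acetone, 0 °C
Reagents that add atoms: 2,2-dimethoxypropane COC(C)(C)OC
Why: Acid-catalysed transketalisation of the cis-diol stops aromatisation and gives the cis-fused dioxolane that later shields the α-face; no stereocentre changes.

Step 3
Reactants: 3 ethyl (3aR,7aS)-2,2-dimethyl-3a,7a-dihydro-1,3-benzodioxole-4-carboxylate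
Product: 4 ethyl (3aR,7aS)-2,2-dimethyl-3a,6,7,7a-tetrahydro-1,3-benzodioxole-4-carboxylate
Conditions: KO2CN=NCO2K, AcOH, MeOH, 0 °C
Reagents that add atoms: none
Why: Diimide reduction takes the cis-disubstituted C11=C12 bond and leaves the trisubstituted ester-bearing alkene; no stereocentre is formed.

Step 4
Reactants: 4 ethyl (3aR,7aS)-2,2-dimethyl-3a,6,7,7a-tetrahydro-1,3-benzodioxole-4-carboxylate
Product: 5 ethyl (3aR,7aS)-2,2-dimethyl-6-oxo-3a,6,7,7a-tetrahydro-1,3-benzodioxole-4-carboxylate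
Conditions: Rh2(cap)4 (dirhodium tetracaprolactamate, 1 mol%), 70% aq. t-BuOOH, CH2Cl2, rt
Reagents that add atoms: tert-butyl hydroperoxide CC(C)(C)OO
Why: Radical allylic (γ-C–H) oxidation by tert-butylperoxyl at the only allylic methylene (C11) gives the γ-keto enoate under base-free conditions, so the β-alkoxy ketone does not eliminate.

Step 5
Reactants: 5 ethyl (3aR,7aS)-2,2-dimethyl-6-oxo-3a,6,7,7a-tetrahydro-1,3-benzodioxole-4-carboxylate
Product: 7 ethyl (3aR,4R,7aS)-6-[(tert-butyldimethylsilyl)oxy]-2,2,4-trimethyl-3a,4,7,7a-tetrahydro-1,3-benzodioxole-4-carboxylate, via lithium enolate 6 (not isolated)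
Conditions: Me2CuLi, Et2O, −78 °C; then TBSCl, HMPA, Et3N, −78 to 0 °C
Reagents that add atoms: lithium dimethylcuprate [Li+].C[Cu-]C; tert-butyldimethylsilyl chloride CC(C)(C)[Si](C)(C)Cl
Why: Gilman conjugate addition goes to the ester-bearing carbon (β to the ketone) and anti to the γ-oxygen at C14, which sets quaternary C1 with methyl trans to O14; the regiodefined C10 enolate is trapped on oxygen.

Step 6
Reactants: 7 the silyl enol ether ester
Product: 8 (3aR,4R,7aS)-6-[(tert-butyldimethylsilyl)oxy]-2,2,4-trimethyl-3a,4,7,7a-tetrahydro-1,3-benzodioxole-4-carbaldehyde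
Conditions: i-Bu2AlH (1.1 equiv), toluene, −78 °C; Rochelle salt work-up
Reagents that add atoms: none
Why: Partial hydride reduction: the neopentyl, β-alkoxy-chelated tetrahedral aluminate is stable at −78 °C and releases the aldehyde only on work-up.

Step 7
Reactants: 8 the ring A aldehyde
Product: 10 (1S)-1-[(3aR,4S,7aS)-6-[(tert-butyldimethylsilyl)oxy]-2,2,4-trimethyl-3a,4,7,7a-tetrahydro-1,3-benzodioxol-4-yl]prop-2-en-1-yl acetate, via bromomagnesium alkoxide 9 (not isolated)
Conditions: MgBr2·OEt2, CH2Cl2, −78 °C; CH2=CHMgBr; then Ac2O, −78 °C to rt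
Reagents that add atoms: vinylmagnesium bromide C=C[Mg]Br; acetic anhydride CC(=O)OC(C)=O
Why: Chelation-controlled Grignard addition (Cram–Reetz 1,3-anti): magnesium bridges the aldehyde oxygen and O14, and the vinyl group attacks the exposed face turned away from ring A, giving 2S; the alkoxide is acetylated in the flask.

**Lactone fragment**

Step 8
Reactants: 11 1,3-dihydroxyacetone (commercial dimer); 12 ethyl 2-(triphenyl-λ5-phosphanylidene)propanoate
Product: 14 4-(hydroxymethyl)-3-methylfuran-2(5H)-one, via hydroxy ester 13 (not isolated)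
Conditions: MeOH, rt to 50 °C
Reagents that add atoms: none
Why: Wittig olefination then lactonisation; the ketone has two identical CH2OH arms, so either alkene geometry has a hydroxymethyl cis to the ester and closes to the same butenolide.

Step 9
Reactants: 14 4-(hydroxymethyl)-3-methylfuran-2(5H)-one
Product: 15 triethyl[(3-methyl-4-{[(triethylsilyl)oxy]methyl}furan-2-yl)oxy]silane
Conditions: TESOTf (2.2 equiv), Et3N, CH2Cl2, 0 °C
Reagents that add atoms: triethylsilyl triflate CC[Si](CC)(CC)OS(=O)(=O)C(F)(F)F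
Why: Soft enolisation (silyl triflate/amine) aromatises the butenolide to the 2-silyloxyfuran and silylates the primary alcohol.

Step 10
Reactants: 15 the 2-silyloxyfuran; 16 2-bromoprop-2-enal (2-bromoacrolein)
Product: 17 (5R)-5-[(1S)-2-bromo-1-[(triethylsilyl)oxy]prop-2-en-1-yl]-3-methyl-4-{[(triethylsilyl)oxy]methyl}furan-2(5H)-one
Conditions: Ti(OiPr)4 (20 mol%), (S)-BINOL ((S)-1,1′-bi-2-naphthol, 20 mol%), Et2O, −20 °C
Reagents that add atoms: none
Why: Catalytic asymmetric vinylogous Mukaiyama aldol (BINOL–titanium type): γ-attack through an open transition state is threo-selective and the catalyst sets C7 (R) and the C6 carbinol (S, inverted later); the silyl group transfers to the new alkoxide.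

Step 11
Reactants: 17 the bis-TES butenolide
Product: 18 (5R)-5-[(1S)-2-bromo-1-[(triethylsilyl)oxy]prop-2-en-1-yl]-4-(hydroxymethyl)-3-methylfuran-2(5H)-one
Conditions: PPTS (pyridinium p-toluenesulfonate, cat.), MeOH/CH2Cl2, 0 °C
Reagents that add atoms: none
Why: Acid-catalysed methanolysis removes the primary TES ether much faster than the secondary one; non-basic, so C7 is not touched.

Step 12
Reactants: 18 the primary alcohol
Product: 19 (2R)-2-[(1S)-2-bromo-1-[(triethylsilyl)oxy]prop-2-en-1-yl]-4-methyl-5-oxo-2,5-dihydrofuran-3-carbaldehyde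
Conditions: MnO2 (activated), CH2Cl2, rt
Reagents that add atoms: none
Why: Neutral allylic oxidation with MnO2 gives the 4-formylbutenolide without base, so the acidic C7–H does not epimerise.

**Union and end game**

Step 13
Reactants: 10 the ring A silyl enol ether; 19 the butenolide aldehyde
Product: 20 seco-ketone (1S,2S,6S,7R,9S,10S,13S,14R): 11-oxo; 9-OTBS; 6-OTES; 2-OAc; 13,14-O-isopropylidene; C3=C4 vinyl; 5-bromo-5(16)-ene; 8(17)-en-19,7-olide
Conditions: HNTf2 (3 mol%), CH2Cl2, −78 °C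
Reagents that add atoms: none
Why: Silyl-transfer Mukaiyama aldol (silyl triflimide formed in the flask): C10 is attacked on the β-face because the α-face is blocked by the axial C14–O bond and the C2 branch, and the open antiperiplanar transition state keeps the butenolide away from quaternary C1, giving the 9,10-syn adduct (9S,10S) with TBS moved to O9.

Step 14
Reactants: 20 seco-ketone
Product: 21 seco-diene (1S,2S,6S,7R,9S,10S,13S,14R): as 20 with 11(20)-methylene
Conditions: Zn, CH2Br2, TiCl4, THF; then CH2Cl2, 0 °C to rt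
Reagents that add atoms: dibromomethane BrCBr
Why: Takai–Lombardo methylenation is non-basic and ketone-selective over lactone and acetate, so C10 does not epimerise and no β-elimination occurs.

Step 15
Reactants: 21 seco-diene
Product: 23 macrocycle (1S,2S,6R,7R,9S,10S,13S,14R): 2-OAc; 13,14-O-isopropylidene; 9-OTBS; 6-OTES; briara-5(16),8(17),11(20)-trien-19,7-olide, via disiamylborane 22 (not isolated)
Conditions: Sia2BH (disiamylborane), THF, 0 °C; then PdCl2(dppf) (10 mol%), AsPh3, K3PO4 (aq.), THF/DMF, 2 mM, rt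
Reagents that add atoms: none
Why: The bulky dialkylborane hydroborates the monosubstituted C3=C4 bond far faster than the 1,1-disubstituted C11=C20 and the bromoalkene, and the intramolecular B-alkyl Suzuki–Miyaura coupling then forms C4–C5 and the ten-membered ring with the exocyclic C5 methylene in place; no stereocentre is created.

Step 16
Reactants: 23 macrocycle
Product: 24 6-alcohol macrocycle (1S,2S,6R,7R,9S,10S,13S,14R)
Conditions: HF·pyridine, pyridine, THF, 0 °C
Reagents that add atoms: none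
Why: Selective desilylation: buffered fluoride removes the secondary TES ether while the hindered C9 TBS ether and the acetonide stay.

Step 17
Reactants: 24 6-alcohol macrocycle
Product: 26 6,8-diol (1S,2S,6R,7S,8S,9S,10S,13S,14R,17R): 2-OAc; 13,14-O-isopropylidene; 9-OTBS; briara-5(16),11(20)-dien-19,7-olide, via cyclic phenylboronate 25 (not isolated)
Conditions: PhB(OH)2, DABCO (1,4-diazabicyclo[2.2.2]octane, 20 mol%), 4 Å MS, CH2Cl2, rt; then H2O2, aq. NaHCO3, 0 °C
Reagents that add atoms: phenylboronic acid OB(O)c1ccccc1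
Why: Proposed new method: the C6 hydroxyl forms a boronic hemiester whose B–OH oxygen adds intramolecularly (six-membered, 6-exo) to C8 of the butenolide under amine catalysis, so O8 must arrive cis to C6 as in the target, C17 equilibrates to the epimer with methyl trans to the C9 branch, and oxidative work-up frees the diol; the closest known reactions are the boronic acid hemiester oxa-Michael addition to δ-hydroxy enones and the hemiacetal oxa-Michael of δ-hydroxy enoates, extended here to a tetrasubstituted butenolide.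

Step 18
Reactants: 26 6,8-diol
Product: 27 6-chloride (1S,2S,6S,7R,8S,9S,10S,13S,14R,17R)
Conditions: PPh3, Cl3CCOCCl3, CH2Cl2, −20 to 0 °C
Reagents that add atoms: hexachloroacetone ClC(Cl)(Cl)C(=O)C(Cl)(Cl)Cl
Why: Appel-type chlorination (triphenylphosphine/hexachloroacetone): chloride displaces the allylic oxyphosphonium by SN2 with inversion and without allylic transposition; the tertiary C8–OH is too hindered to react.

Step 19
Reactants: 27 6-chloride
Product: 28 2-O-acetyl-8,9,13,14-tetraol (1R,2S,6S,7R,8R,9S,10S,13S,14R,17R)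
Conditions: 48% aq. HF, MeCN, 0 °C to rt
Reagents that add atoms: none
Why: Mild acidic global deprotection (acetonide hydrolysis and desilylation) that the allylic chloride, the exocyclic alkenes and the β-hydroxy lactone tolerate.

Step 20
Reactants: 28 tetraol
Product: 29 2,9,13,14-tetraacetate diene (1S,2S,6S,7R,8R,9S,10S,13S,14R,17R)
Conditions: Ac2O, pyridine, DMAP (4-(dimethylamino)pyridine, cat.), CH2Cl2, 0 °C to rt
Reagents that add atoms: acetic anhydride CC(=O)OC(C)=O
Why: Nucleophile-catalysed acetylation of the three secondary alcohols; the tertiary C8–OH stays free under these conditions.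

Step 21
Reactants: 29 tetraacetate diene
Product: 30 target CNP0195129.3 (1S,2S,6S,7R,8R,9S,10S,11R,13S,14R,17R)
Conditions: mCPBA, NaHCO3, CH2Cl2, 0 °C
Reagents that add atoms: 3-chloroperbenzoic acid O=C(OO)c1cccc(Cl)c1
Why: Prilezhaev epoxidation takes the electron-richer C11=C20 bond (C5=C16 is deactivated by the allylic chloride) from the α-face, because the β-face is blocked by the axial C15 methyl, giving 11R.

**Compound list**

1 | ethyl benzoate | CCOC(=O)c1ccccc1 | starting material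
2 | ethyl (5S,6R)-5,6-dihydroxycyclohexa-1,3-diene-1-carboxylate | CCOC(=O)C1=CC=C[C@H](O)[C@@H]1O | intermediate
3 | ethyl (3aR,7aS)-2,2-dimethyl-3a,7a-dihydro-1,3-benzodioxole-4-carboxylate | CCOC(=O)C1=CC=C[C@@H]2OC(C)(C)O[C@H]12 | intermediate
4 | ethyl (3aR,7aS)-2,2-dimethyl-3a,6,7,7a-tetrahydro-1,3-benzodioxole-4-carboxylate | CCOC(=O)C1=CCC[C@@H]2OC(C)(C)O[C@H]12 | intermediate
5 | ethyl (3aR,7aS)-2,2-dimethyl-6-oxo-3a,6,7,7a-tetrahydro-1,3-benzodioxole-4-carboxylate | CCOC(=O)C1=CC(=O)C[C@@H]2OC(C)(C)O[C@H]12 | intermediate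
6 | lithium enolate of ethyl (3aR,4R,7aS)-2,2,4-trimethyl-6-oxohexahydro-1,3-benzodioxole-4-carboxylate | CCOC(=O)[C@@]1(C)[C@@H](OC(C)(C)O2)[C@@H]2CC([O-])=C1.[Li+] | intermediate
7 | ethyl (3aR,4R,7aS)-6-[(tert-butyldimethylsilyl)oxy]-2,2,4-trimethyl-3a,4,7,7a-tetrahydro-1,3-benzodioxole-4-carboxylate | CCOC(=O)[C@@]1(C)[C@@H](OC(C)(C)O2)[C@@H]2CC(O[Si](C)(C)C(C)(C)C)=C1 | intermediate
8 | (3aR,4R,7aS)-6-[(tert-butyldimethylsilyl)oxy]-2,2,4-trimethyl-3a,4,7,7a-tetrahydro-1,3-benzodioxole-4-carbaldehyde | O=C[C@@]1(C)[C@@H](OC(C)(C)O2)[C@@H]2CC(O[Si](C)(C)C(C)(C)C)=C1 | intermediate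
9 | bromomagnesium alkoxide from vinyl addition to 8 (C2 as in 10) | C=C[C@H]([O-])[C@@]1(C)[C@@H](OC(C)(C)O2)[C@@H]2CC(O[Si](C)(C)C(C)(C)C)=C1.[Mg+2].[Br-] | intermediate
10 | (1S)-1-[(3aR,4S,7aS)-6-[(tert-butyldimethylsilyl)oxy]-2,2,4-trimethyl-3a,4,7,7a-tetrahydro-1,3-benzodioxol-4-yl]prop-2-en-1-yl acetate | C=C[C@H](OC(C)=O)[C@@]1(C)[C@@H](OC(C)(C)O2)[C@@H]2CC(O[Si](C)(C)C(C)(C)C)=C1 | intermediate
11 | 1,3-dihydroxyacetone | OCC(=O)CO | starting material
12 | ethyl 2-(triphenyl-λ5-phosphanylidene)propanoate | CCOC(=O)C(C)=P(c1ccccc1)(c1ccccc1)c1ccccc1 | starting material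
13 | ethyl 4-hydroxy-3-(hydroxymethyl)-2-methylbut-2-enoate | CCOC(=O)C(C)=C(CO)CO | intermediate
14 | 4-(hydroxymethyl)-3-methylfuran-2(5H)-one | CC1=C(CO)COC1=O | intermediate
15 | triethyl[(3-methyl-4-{[(triethylsilyl)oxy]methyl}furan-2-yl)oxy]silane | CC[Si](CC)(CC)OCc1coc(O[Si](CC)(CC)CC)c1C | intermediate
16 | 2-bromoprop-2-enal | C=C(Br)C=O | starting material
17 | (5R)-5-[(1S)-2-bromo-1-[(triethylsilyl)oxy]prop-2-en-1-yl]-3-methyl-4-{[(triethylsilyl)oxy]methyl}furan-2(5H)-one | O=C1O[C@@H]([C@H](O[Si](CC)(CC)CC)C(Br)=C)C(CO[Si](CC)(CC)CC)=C1C | intermediate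
18 | (5R)-5-[(1S)-2-bromo-1-[(triethylsilyl)oxy]prop-2-en-1-yl]-4-(hydroxymethyl)-3-methylfuran-2(5H)-one | O=C1O[C@@H]([C@H](O[Si](CC)(CC)CC)C(Br)=C)C(CO)=C1C | intermediate
19 | (2R)-2-[(1S)-2-bromo-1-[(triethylsilyl)oxy]prop-2-en-1-yl]-4-methyl-5-oxo-2,5-dihydrofuran-3-carbaldehyde | O=C1O[C@@H]([C@H](O[Si](CC)(CC)CC)C(Br)=C)C(C=O)=C1C | intermediate
20 | seco-ketone (1S,2S,6S,7R,9S,10S,13S,14R): 11-oxo; 9-OTBS; 6-OTES; 2-OAc; 13,14-O-isopropylidene; C3=C4 vinyl; 5-bromo-5(16)-ene; 8(17)-en-19,7-olide | C=C[C@H](OC(C)=O)[C@@]1(C)[C@@H](OC(C)(C)O2)[C@@H]2CC(=O)[C@@H]1[C@H](O[Si](C)(C)C(C)(C)C)C3=C(C)C(=O)O[C@H]3[C@H](O[Si](CC)(CC)CC)C(Br)=C | intermediate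
21 | seco-diene (1S,2S,6S,7R,9S,10S,13S,14R): as 20 with 11(20)-methylene | C=C[C@H](OC(C)=O)[C@@]1(C)[C@@H](OC(C)(C)O2)[C@@H]2CC(=C)[C@@H]1[C@H](O[Si](C)(C)C(C)(C)C)C3=C(C)C(=O)O[C@H]3[C@H](O[Si](CC)(CC)CC)C(Br)=C | intermediate
22 | C4-bis(3-methylbutan-2-yl)borane from 21 | CC(C)C(C)B(C(C)C(C)C)CC[C@H](OC(C)=O)[C@@]1(C)[C@@H](OC(C)(C)O2)[C@@H]2CC(=C)[C@@H]1[C@H](O[Si](C)(C)C(C)(C)C)C3=C(C)C(=O)O[C@H]3[C@H](O[Si](CC)(CC)CC)C(Br)=C | intermediate
23 | macrocycle (1S,2S,6R,7R,9S,10S,13S,14R): 2-OAc; 13,14-O-isopropylidene; 9-OTBS; 6-OTES; briara-5(16),8(17),11(20)-trien-19,7-olide | C=C1CC[C@H](OC(C)=O)[C@@]2(C)[C@@H](OC(C)(C)O4)[C@@H]4CC(=C)[C@@H]2[C@H](O[Si](C)(C)C(C)(C)C)C2=C(C)C(=O)O[C@H]2[C@@H]1O[Si](CC)(CC)CC | intermediate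
24 | 6-alcohol macrocycle (1S,2S,6R,7R,9S,10S,13S,14R): as 23 with 6-OH | C=C1CC[C@H](OC(C)=O)[C@@]2(C)[C@@H](OC(C)(C)O4)[C@@H]4CC(=C)[C@@H]2[C@H](O[Si](C)(C)C(C)(C)C)C2=C(C)C(=O)O[C@H]2[C@@H]1O | intermediate
25 | cyclic phenylboronate bridging O6 and O8 of the saturated lactone | C=C1CC[C@H](OC(C)=O)[C@@]2(C)[C@@H](OC(C)(C)O4)[C@@H]4CC(=C)[C@@H]2[C@H](O[Si](C)(C)C(C)(C)C)[C@]2(OB(c3ccccc3)O5)[C@@H](C)C(=O)O[C@H]2[C@@H]15 | intermediate
26 | 6,8-diol (1S,2S,6R,7S,8S,9S,10S,13S,14R,17R): 2-OAc; 13,14-O-isopropylidene; 9-OTBS; briara-5(16),11(20)-dien-19,7-olide | C=C1CC[C@H](OC(C)=O)[C@@]2(C)[C@@H](OC(C)(C)O4)[C@@H]4CC(=C)[C@@H]2[C@H](O[Si](C)(C)C(C)(C)C)[C@]2(O)[C@@H](C)C(=O)O[C@H]2[C@@H]1O | intermediate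
27 | 6-chloride (1S,2S,6S,7R,8S,9S,10S,13S,14R,17R): as 26 with 6-Cl inverted | C=C1CC[C@H](OC(C)=O)[C@@]2(C)[C@@H](OC(C)(C)O4)[C@@H]4CC(=C)[C@@H]2[C@H](O[Si](C)(C)C(C)(C)C)[C@]2(O)[C@@H](C)C(=O)O[C@H]2[C@H]1Cl | intermediate
28 | 2-O-acetyl-8,9,13,14-tetraol (1R,2S,6S,7R,8R,9S,10S,13S,14R,17R) | C=C1CC[C@H](OC(C)=O)[C@@]2(C)[C@@H](O)[C@@H](O)CC(=C)[C@@H]2[C@H](O)[C@]2(O)[C@@H](C)C(=O)O[C@H]2[C@H]1Cl | intermediate
29 | 2,9,13,14-tetraacetate diene (1S,2S,6S,7R,8R,9S,10S,13S,14R,17R) | C=C1CC[C@H](OC(C)=O)[C@@]2(C)[C@@H](OC(C)=O)[C@@H](OC(C)=O)CC(=C)[C@@H]2[C@H](OC(C)=O)[C@]2(O)[C@@H](C)C(=O)O[C@H]2[C@H]1Cl | intermediate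
30 | CNP0195129.3 (1S,2S,6S,7R,8R,9S,10S,11R,13S,14R,17R) | C=C1CC[C@H](OC(C)=O)[C@@]2(C)[C@@H](OC(C)=O)[C@@H](OC(C)=O)C[C@]3(CO3)[C@@H]2[C@H](OC(C)=O)[C@]2(O)[C@@H](C)C(=O)O[C@H]2[C@H]1Cl | target

**Step count and risks**

Total steps: 21 (ring A fragment 7, lactone fragment 5, union and end game 9). Longest linear sequence: 16 steps (steps 1–7, then 13–21).

Most likely to fail, with fallbacks:

Step 10. The threo selectivity and ee may be modest with a 3,4-disubstituted silyloxyfuran and an α-bromo enal, and the sense of induction is assumed. The fallback sets out from 15: BF3·OEt2 in CH2Cl2 at −78 °C adds 15 to 16 threo-selectively but without enantiocontrol. This gives the (5R,1′S)-alcohol F1 together with its enantiomer F2; the two are separated by preparative chromatography on a chiral phase. F1 is silylated (TESCl, imidazole), which rejoins the route at 17.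

Step 15. The hydroboration must distinguish C3=C4 from C11=C20, the ring is medium-sized, and the base can epimerise C7. The fallback sets out from 10, where the vinyl group is the only reactive alkene: 9-BBN gives the B-alkyl-9-BBN adduct F3. F3 is cross-coupled intermolecularly with 19 (PdCl2(dppf), AsPh3, K3PO4) to the seco-aldehyde F4. The ring is then closed at C9–C10 by HNTf2-catalysed intramolecular Mukaiyama aldol at high dilution to the macrocyclic 11-ketone F5. Takai–Lombardo methylenation of F5 rejoins the route at 23.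

Step 17. This is a new extension: a tertiary C–O bond must form at a tetrasubstituted butenolide and the addition is reversible. The fallback sets out from 24: t-BuOOLi in THF at −20 °C, with the lithium alkoxide of the C6 hydroxyl directing the peroxide to its own face, gives the 8,17-epoxy lactone F6. SmI2 in THF/MeOH at −78 °C opens the C17–O bond reductively, and protonation with equilibration at C17 rejoins the route at 26.

**Further compounds**

F1 | step 10 | (5R)-5-[(1S)-2-bromo-1-hydroxyprop-2-en-1-yl]-3-methyl-4-{[(triethylsilyl)oxy]methyl}furan-2(5H)-one | O=C1O[C@@H]([C@H](O)C(Br)=C)C(CO[Si](CC)(CC)CC)=C1C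
F2 | step 10 | (5S)-5-[(1R)-2-bromo-1-hydroxyprop-2-en-1-yl]-3-methyl-4-{[(triethylsilyl)oxy]methyl}furan-2(5H)-one | O=C1O[C@H]([C@@H](O)C(Br)=C)C(CO[Si](CC)(CC)CC)=C1C
F3 | step 15 | B-alkyl-9-BBN adduct of 10 (boron on C4) | B1(CC[C@H](OC(C)=O)[C@@]3(C)[C@@H](OC(C)(C)O4)[C@@H]4CC(O[Si](C)(C)C(C)(C)C)=C3)C2CCCC1CCC2
F4 | step 15 | seco-aldehyde with C4–C5 joined, C9 aldehyde and ring A silyl enol ether | C=C(CC[C@H](OC(C)=O)[C@@]1(C)[C@@H](OC(C)(C)O2)[C@@H]2CC(O[Si](C)(C)C(C)(C)C)=C1)[C@@H](O[Si](CC)(CC)CC)[C@@H]1OC(=O)C(C)=C1C=O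
F5 | step 15 | macrocyclic 11-ketone (23 with C11=O in place of the methylene) | C=C1CC[C@H](OC(C)=O)[C@@]2(C)[C@@H](OC(C)(C)O4)[C@@H]4CC(=O)[C@@H]2[C@H](O[Si](C)(C)C(C)(C)C)C2=C(C)C(=O)O[C@H]2[C@@H]1O[Si](CC)(CC)CC
F6 | step 17 | 8,17-epoxy lactone from 24 (epoxide cis to C6) | C=C1CC[C@H](OC(C)=O)[C@@]2(C)[C@@H](OC(C)(C)O4)[C@@H]4CC(=C)[C@@H]2[C@H](O[Si](C)(C)C(C)(C)C)[C@@]25O[C@@]5(C)C(=O)O[C@H]2[C@@H]1O
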